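**Retrosynthetic overview**
- The C3 ester is made late by Mitsunobu inversion of a cis C3 alcohol with the silyl-protected (Z)-2-(hydroxymethyl)but-2-enoic acid (built from crotonaldehyde); a silyl-to-acetate exchange finishes the route.
- The isopropenyl methyl comes from palladium-catalysed methylation of a 1-borylvinyl group; the acetyl group travels as a dioxolane until the alcohol stage.
- Feature the strategy rests on: C2 carries O1, the isopropenyl group and the bond to carbinol carbon C3, so C2 is the γ-carbon of a 2-boryl γ-aryloxy allylcopper and C3 is the carbon of an ortho aldehyde. The C2–C3 bond and the dihydrofuran ring (O1, C2, C3, C3a, C7a) are formed together by copper-catalysed borylative cyclisation of an allenyl ether aldehyde with B2pin2. This is the only ring made; the benzene ring is bought.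
- The allenyl ether aldehyde comes from 4'-hydroxyacetophenone by ketalisation, ortho-formylation, O-propargylation and base isomerisation.

Key step: step 5

Assumption: the sense of induction of the copper–bisphosphine catalyst in step 5 cannot be assigned in advance, so the ligand enantiomer that delivers (2R,3R)-9 is the one used; it is written below as (R,R)-Ph-BPE.

**Step 1**
Reactants: 1 4'-hydroxyacetophenone
Product: 2 4-(2-methyl-1,3-dioxolan-2-yl)phenol
Conditions: ethylene glycol (3 equiv), p-TsOH·H2O (2 mol%), toluene, reflux, Dean–Stark; NaHCO3 quench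
Reagents that add atoms: ethylene glycol, OCCO
Why: Acid-catalysed ketalisation driven to completion by azeotropic removal of water; the phenol is untouched and no stereocentre is formed.

**Step 2**
Reactants: 2 4-(2-methyl-1,3-dioxolan-2-yl)phenol
Product: 3 2-hydroxy-5-(2-methyl-1,3-dioxolan-2-yl)benzaldehyde
Conditions: MgCl2 (1.5 equiv), Et3N (3.75 equiv), (CH2O)n (6 equiv), MeCN, reflux; cold aq. NH4Cl work-up
Reagents that add atoms: paraformaldehyde (as formaldehyde), C=O
Why: Casnati–Skattebøl ortho-formylation, in which the magnesium phenoxide delivers formaldehyde to the free ortho position (para is blocked) and a second formaldehyde oxidises the hydroxymethyl intermediate; the basic medium and near-neutral work-up should keep the ketal intact.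

**Step 3**
Reactants: 3 2-hydroxy-5-(2-methyl-1,3-dioxolan-2-yl)benzaldehyde; 4 propargyl bromide
Product: 5 5-(2-methyl-1,3-dioxolan-2-yl)-2-(prop-2-yn-1-yloxy)benzaldehyde
Conditions: K2CO3 (1.5 equiv), DMF, rt
Reagents that add atoms: none
Why: Williamson etherification of the acidic salicylaldehyde phenol with a primary propargylic bromide under mild carbonate base, which neither the ketal nor the aldehyde should notice.

**Step 4**
Reactants: 5 5-(2-methyl-1,3-dioxolan-2-yl)-2-(prop-2-yn-1-yloxy)benzaldehyde
Product: 6 5-(2-methyl-1,3-dioxolan-2-yl)-2-(propa-1,2-dien-1-yloxy)benzaldehyde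
Conditions: KOtBu (20 mol%), THF, 0 °C to rt
Reagents that add atoms: none
Why: Base-catalysed prototropic propargyl-to-allenyl ether isomerisation with catalytic alkoxide; the aldehyde has no α-hydrogen and the ketal keeps the methyl ketone from forming an enolate.

**Step 5**
Reactants: 6 5-(2-methyl-1,3-dioxolan-2-yl)-2-(propa-1,2-dien-1-yloxy)benzaldehyde; 7 bis(pinacolato)diboron (1.2 equiv)
Product: 9 (2R,3R)-5-(2-methyl-1,3-dioxolan-2-yl)-2-[1-(4,4,5,5-tetramethyl-1,3,2-dioxaborolan-2-yl)ethenyl]-2,3-dihydro-1-benzofuran-3-ol (cis), via O-pinacolboryl ether 8 (not isolated)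
Conditions: CuCl (5 mol%), (R,R)-Ph-BPE (6 mol%), NaOtBu (20 mol%), THF (0.05 M), 0 °C to rt; then pH 7 aq. phosphate buffer
Reagents that add atoms: none
Why: Proposed new method: a ligated copper boryl (from CuCl, NaOtBu and B2pin2) should add across the terminal C=C of the allenyl ether, boron to the central carbon and copper to CH2 from the face away from the aryloxy group, giving a (Z)-2-boryl-γ-aryloxyallylcopper whose γ-carbon adds to the ortho aldehyde through a six-membered cyclic transition state, after which σ-bond metathesis of the copper alkoxide with B2pin2 releases boryl ether 8 and regenerates the copper boryl; the closest known reaction type is the copper-catalysed enantioselective borylative coupling of allenes with aldehydes between separate partners, and allenyl aldehydes of this tether topology are known to close to cis 2-alkenyl cycloalkanols through other allylmetal species. The dihydrofuran ring (O1–C2–C3–C3a–C7a) closes by 5-exo-trig attack of C2 on the carbonyl carbon, whereas attack through the CH2 terminus would need a seven-membered ring. C2 and C3 are set together: their cis relationship should follow from the chair-like transition state being fused to the nearly planar forming five-membered ring (aryloxy axial, aryl equatorial, as the Z allylcopper provides), and the absolute sense from the chiral bisphosphine on copper, which selects the aldehyde and allyl faces. The step needs chemoselectivity for borylcupration of the allene over the aldehyde, which the higher reactivity of the terminal allene π-bond toward phosphine–copper boryls and the fast intramolecular trapping should secure, while the ketal keeps the methyl ketone out of enolisation and allyl addition.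

**Step 6**
Reactants: 9 (2R,3R)-5-(2-methyl-1,3-dioxolan-2-yl)-2-[1-(4,4,5,5-tetramethyl-1,3,2-dioxaborolan-2-yl)ethenyl]-2,3-dihydro-1-benzofuran-3-ol
Product: 10 (2R,3R)-5-(2-methyl-1,3-dioxolan-2-yl)-2-(prop-1-en-2-yl)-2,3-dihydro-1-benzofuran-3-ol (cis)
Conditions: MeI (3 equiv), Pd2(dba)3 (2.5 mol%), P(o-tol)3 (10 mol%), K2CO3 (3 equiv), DMF/H2O (9:1), 60 °C
Reagents that add atoms: iodomethane, CI
Why: Suzuki–Miyaura cross-coupling of the alkenyl pinacol boronate with methyl iodide under conditions developed for rapid methylation of alkenylboronates; the neighbouring hydroxyl may coordinate boron and assist transmetallation, and neither stereocentre is touched.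

**Step 7**
Reactants: 10 (2R,3R)-5-(2-methyl-1,3-dioxolan-2-yl)-2-(prop-1-en-2-yl)-2,3-dihydro-1-benzofuran-3-ol
Product: 11 1-[(2R,3R)-3-hydroxy-2-(prop-1-en-2-yl)-2,3-dihydro-1-benzofuran-5-yl]ethan-1-one (cis)
Conditions: PPTS (20 mol%), acetone/H2O (9:1), rt
Reagents that add atoms: water, O
Why: Mild acid-catalysed ketal hydrolysis, accelerated by the para ring oxygen that stabilises the oxocarbenium ion, so that conditions too weak to ionise or dehydrate the benzylic alcohol should suffice.

**Step 8**
Reactants: 12 (E)-crotonaldehyde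
Product: 14 (Z)-2-bromobut-2-enal, via 2,3-dibromobutanal 13 (not isolated)
Conditions: Br2 (1.0 equiv), CH2Cl2, 0 °C; then Et3N (1.2 equiv), 0 °C to rt
Reagents that add atoms: bromine, BrBr
Why: Bromination–dehydrobromination: addition of bromine to the enal and amine-induced loss of HBr through the acidic α-hydrogen give the more stable isomer with the formyl group trans to the methyl group, which is Z by the sequence rule.

**Step 9**
Reactants: 14 (Z)-2-bromobut-2-enal
Product: 15 (Z)-2-bromobut-2-en-1-ol
Conditions: NaBH4, CeCl3·7H2O, MeOH, 0 °C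
Reagents that add atoms: none
Why: Luche 1,2-reduction of the enal, which leaves the vinyl bromide and the alkene geometry unchanged.

**Step 10**
Reactants: 15 (Z)-2-bromobut-2-en-1-ol
Product: 16 (Z)-[(2-bromobut-2-en-1-yl)oxy](tert-butyl)dimethylsilane
Conditions: TBSCl (1.1 equiv), imidazole (2 equiv), CH2Cl2, rt
Reagents that add atoms: tert-butyldimethylsilyl chloride, CC(C)(C)[Si](C)(C)Cl
Why: Standard silylation of a primary allylic alcohol, giving an ether that tolerates the organolithium step and the Mitsunobu reaction.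

**Step 11**
Reactants: 16 (Z)-[(2-bromobut-2-en-1-yl)oxy](tert-butyl)dimethylsilane
Product: 18 (Z)-2-{[tert-butyl(dimethyl)silyl]oxymethyl}but-2-enoic acid, via vinyllithium 17 (not isolated)
Conditions: t-BuLi (2.1 equiv), Et2O, −78 °C; CO2 (g), −78 °C; cold dil. HCl to pH 3–4
Reagents that add atoms: carbon dioxide, O=C=O
Why: Bromine–lithium exchange with retention of alkene geometry followed by carboxylation; at −78 °C the vinyllithium should be configurationally stable and silyl migration suppressed, so the carboxyl group ends up cis to the methyl group.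

**Step 12**
Reactants: 11 1-[(2R,3R)-3-hydroxy-2-(prop-1-en-2-yl)-2,3-dihydro-1-benzofuran-5-yl]ethan-1-one; 18 (Z)-2-{[tert-butyl(dimethyl)silyl]oxymethyl}but-2-enoic acid (1.5 equiv)
Product: 19 (2R,3S)-5-acetyl-2-(prop-1-en-2-yl)-2,3-dihydro-1-benzofuran-3-yl (2Z)-2-{[tert-butyl(dimethyl)silyl]oxymethyl}but-2-enoate (trans)
Conditions: PPh3 (1.5 equiv), DIAD (1.5 equiv), THF, 0 °C to rt
Reagents that add atoms: none
Why: Mitsunobu esterification, in which the carboxylate of 18 displaces the oxyphosphonium group in an SN2 step from the face carrying only the C2 hydrogen, so C3 is inverted (R to S) to the trans ester; the acid is never activated at its acyl carbon and so keeps its Z geometry, and the para acetyl group lowers the donor power of O1 and disfavours ionisation at C3.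

**Step 13**
Reactants: 19 (2R,3S)-5-acetyl-2-(prop-1-en-2-yl)-2,3-dihydro-1-benzofuran-3-yl (2Z)-2-{[tert-butyl(dimethyl)silyl]oxymethyl}but-2-enoate
Product: 20 (2R,3S)-5-acetyl-2-(prop-1-en-2-yl)-2,3-dihydro-1-benzofuran-3-yl (2Z)-2-(hydroxymethyl)but-2-enoate
Conditions: HF·pyridine, THF/pyridine, 0 °C to rt
Reagents that add atoms: none
Why: Fluoride-mediated cleavage of a primary silyl ether under buffered, weakly acidic conditions that avoid the basicity of naked fluoride toward the benzylic ester.

**Step 14**
Reactants: 20 (2R,3S)-5-acetyl-2-(prop-1-en-2-yl)-2,3-dihydro-1-benzofuran-3-yl (2Z)-2-(hydroxymethyl)but-2-enoate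
Product: 21 (2R,3S)-5-acetyl-2-(prop-1-en-2-yl)-2,3-dihydro-1-benzofuran-3-yl (2Z)-2-(acetoxymethyl)but-2-enoate (target)
Conditions: Ac2O (1.5 equiv), pyridine, CH2Cl2, 0 °C to rt
Reagents that add atoms: acetic anhydride, CC(=O)OC(C)=O
Why: Acetylation of the primary alcohol with acetic anhydride and pyridine alone; a stronger nucleophilic amine catalyst is left out so that the resulting allylic acetate is not attacked in SN2′ fashion and the alkene geometry is kept.

**Compound list**
1 | 4'-hydroxyacetophenone | CC(=O)c1ccc(O)cc1 | starting material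
2 | 4-(2-methyl-1,3-dioxolan-2-yl)phenol | CC1(c2ccc(O)cc2)OCCO1 | intermediate
3 | 2-hydroxy-5-(2-methyl-1,3-dioxolan-2-yl)benzaldehyde | CC1(c2ccc(O)c(C=O)c2)OCCO1 | intermediate
4 | propargyl bromide | C#CCBr | starting material
5 | 5-(2-methyl-1,3-dioxolan-2-yl)-2-(prop-2-yn-1-yloxy)benzaldehyde | C#CCOc1ccc(C2(C)OCCO2)cc1C=O | intermediate
6 | 5-(2-methyl-1,3-dioxolan-2-yl)-2-(propa-1,2-dien-1-yloxy)benzaldehyde | C=C=COc1ccc(C2(C)OCCO2)cc1C=O | intermediate
7 | bis(pinacolato)diboron | CC1(C)OB(OC1(C)C)B1OC(C)(C)C(C)(C)O1 | starting material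
8 | O-pinacolboryl ether of 9: (2R,3R)-3-[(4,4,5,5-tetramethyl-1,3,2-dioxaborolan-2-yl)oxy]-5-(2-methyl-1,3-dioxolan-2-yl)-2-[1-(4,4,5,5-tetramethyl-1,3,2-dioxaborolan-2-yl)ethenyl]-2,3-dihydro-1-benzofuran | C=C(B1OC(C)(C)C(C)(C)O1)[C@H]1Oc2ccc(C3(C)OCCO3)cc2[C@H]1OB1OC(C)(C)C(C)(C)O1 | intermediate
9 | (2R,3R)-5-(2-methyl-1,3-dioxolan-2-yl)-2-[1-(4,4,5,5-tetramethyl-1,3,2-dioxaborolan-2-yl)ethenyl]-2,3-dihydro-1-benzofuran-3-ol (cis) | C=C(B1OC(C)(C)C(C)(C)O1)[C@H]1Oc2ccc(C3(C)OCCO3)cc2[C@H]1O | intermediate
10 | (2R,3R)-5-(2-methyl-1,3-dioxolan-2-yl)-2-(prop-1-en-2-yl)-2,3-dihydro-1-benzofuran-3-ol (cis) | C=C(C)[C@H]1Oc2ccc(C3(C)OCCO3)cc2[C@H]1O | intermediate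
11 | 1-[(2R,3R)-3-hydroxy-2-(prop-1-en-2-yl)-2,3-dihydro-1-benzofuran-5-yl]ethan-1-one (cis) | C=C(C)[C@H]1Oc2ccc(C(C)=O)cc2[C@H]1O | intermediate
12 | (E)-crotonaldehyde | C/C=C/C=O | starting material
13 | 2,3-dibromobutanal (stereoisomer mixture; both centres are lost on elimination) | CC(Br)C(Br)C=O | intermediate
14 | (Z)-2-bromobut-2-enal | C/C=C(\Br)C=O | intermediate
15 | (Z)-2-bromobut-2-en-1-ol | C/C=C(\Br)CO | intermediate
16 | (Z)-[(2-bromobut-2-en-1-yl)oxy](tert-butyl)dimethylsilane | C/C=C(\Br)CO[Si](C)(C)C(C)(C)C | intermediate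
17 | (E)-[1-{[tert-butyl(dimethyl)silyl]oxy}but-2-en-2-yl]lithium (geometry of 16 retained; the descriptor changes because lithium ranks below carbon) | C/C=C(\[Li])CO[Si](C)(C)C(C)(C)C | intermediate
18 | (Z)-2-{[tert-butyl(dimethyl)silyl]oxymethyl}but-2-enoic acid | C/C=C(\C(=O)O)CO[Si](C)(C)C(C)(C)C | intermediate
19 | (2R,3S)-5-acetyl-2-(prop-1-en-2-yl)-2,3-dihydro-1-benzofuran-3-yl (2Z)-2-{[tert-butyl(dimethyl)silyl]oxymethyl}but-2-enoate | C=C(C)[C@H]1Oc2ccc(C(C)=O)cc2[C@@H]1OC(=O)/C(=C\C)CO[Si](C)(C)C(C)(C)C | intermediate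
20 | (2R,3S)-5-acetyl-2-(prop-1-en-2-yl)-2,3-dihydro-1-benzofuran-3-yl (2Z)-2-(hydroxymethyl)but-2-enoate | C=C(C)[C@H]1Oc2ccc(C(C)=O)cc2[C@@H]1OC(=O)/C(=C\C)CO | intermediate
21 | (2R,3S)-5-acetyl-2-(prop-1-en-2-yl)-2,3-dihydro-1-benzofuran-3-yl (2Z)-2-(acetoxymethyl)but-2-enoate | C=C(C)[C@H]1Oc2ccc(C(C)=O)cc2[C@@H]1OC(=O)/C(=C\C)COC(C)=O | target

**Step count**
Total: 14 steps. Longest linear sequence: 10 steps (steps 1–7, then 12–14); the side-chain acid takes steps 8–11.

**Steps most likely to fail**

Step 5 (the new cyclisation). The copper boryl may add to the aldehyde instead of the allene, the allylcopper may be protonated or react between molecules before it closes, or face selection by the ligand may be poor.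
Fallback, setting out from 6 and returning at 10: the allenyl aldehyde is cyclised by the known nickel-catalysed alkylative coupling of allenes, aldehydes and organozincs (Ni(cod)2 10 mol%, Me2Zn, THF, 0 °C). This transfers methyl to the central allene carbon and closes the ring to the cis homoallylic alcohol, so it should give racemic cis-5-(2-methyl-1,3-dioxolan-2-yl)-2-(prop-1-en-2-yl)-2,3-dihydro-1-benzofuran-3-ol F1 with the isopropenyl group already in place. Kinetic resolution by lipase-catalysed acetylation (Candida antarctica lipase B, vinyl acetate, MTBE) is expected, by analogy with 1-indanol with the aryl ring as the large group, to convert the unwanted enantiomer into (2S,3S)-5-(2-methyl-1,3-dioxolan-2-yl)-2-(prop-1-en-2-yl)-2,3-dihydro-1-benzofuran-3-yl acetate F2 and to leave the (2R,3R)-alcohol, which is 10. Steps 5 and 6 are bypassed.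

Step 12 (Mitsunobu inversion). The activated C3 oxygen is anti to the C2 hydrogen, so anti elimination to the aromatic benzofuran can compete with substitution; acyl transfer with retention or partial ionisation at C3 would erode the trans configuration.
Fallback, setting out from 11 and returning at 19: inversion and acylation are separated. Mitsunobu reaction with 4-nitrobenzoic acid (PPh3, DIAD, toluene, 0 °C), a small and more acidic pronucleophile whose less basic carboxylate favours substitution, should give (2R,3S)-5-acetyl-2-(prop-1-en-2-yl)-2,3-dihydro-1-benzofuran-3-yl 4-nitrobenzoate F3. Methanolysis (K2CO3, MeOH, 0 °C) would release the trans alcohol 1-[(2R,3S)-3-hydroxy-2-(prop-1-en-2-yl)-2,3-dihydro-1-benzofuran-5-yl]ethan-1-one F4. Acid 18 is converted with 2,4,6-trichlorobenzoyl chloride and Et3N in toluene into (Z)-2-{[tert-butyl(dimethyl)silyl]oxymethyl}but-2-enoic 2,4,6-trichlorobenzoic anhydride F5, which acylates F4 with retention (toluene, 80 °C, no nucleophilic amine, conditions under which angelate-type acids keep their Z geometry) to give 19.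

Step 4 (allene formation beside a free aldehyde). The transient α-oxy propargyl/allenyl anion or the alkoxide may add to the neighbouring aldehyde, and the isomerisation may run on to the 1-propynyl ether.
Fallback, setting out from 5 and returning at 6: the aldehyde is taken out of play during the base step. NaBH4 in MeOH gives [5-(2-methyl-1,3-dioxolan-2-yl)-2-(prop-2-yn-1-yloxy)phenyl]methanol F6. TBSCl and imidazole give tert-butyl(dimethyl){[5-(2-methyl-1,3-dioxolan-2-yl)-2-(prop-2-yn-1-yloxy)phenyl]methoxy}silane F7. Catalytic KOtBu in THF gives tert-butyl(dimethyl){[5-(2-methyl-1,3-dioxolan-2-yl)-2-(propa-1,2-dien-1-yloxy)phenyl]methoxy}silane F8. TBAF in THF gives [5-(2-methyl-1,3-dioxolan-2-yl)-2-(propa-1,2-dien-1-yloxy)phenyl]methanol F9, and oxidation with MnO2 in CH2Cl2 returns aldehyde 6.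

**Further compounds**
F1 | step 5 | racemic cis-5-(2-methyl-1,3-dioxolan-2-yl)-2-(prop-1-en-2-yl)-2,3-dihydro-1-benzofuran-3-ol (both enantiomers) | C=C(C)[C@H]1Oc2ccc(C3(C)OCCO3)cc2[C@H]1O.C=C(C)[C@@H]1Oc2ccc(C3(C)OCCO3)cc2[C@@H]1O
F2 | step 5 | (2S,3S)-5-(2-methyl-1,3-dioxolan-2-yl)-2-(prop-1-en-2-yl)-2,3-dihydro-1-benzofuran-3-yl acetate | C=C(C)[C@@H]1Oc2ccc(C3(C)OCCO3)cc2[C@@H]1OC(C)=O
F3 | step 12 | (2R,3S)-5-acetyl-2-(prop-1-en-2-yl)-2,3-dihydro-1-benzofuran-3-yl 4-nitrobenzoate | C=C(C)[C@H]1Oc2ccc(C(C)=O)cc2[C@@H]1OC(=O)c1ccc([N+](=O)[O-])cc1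
F4 | step 12 | 1-[(2R,3S)-3-hydroxy-2-(prop-1-en-2-yl)-2,3-dihydro-1-benzofuran-5-yl]ethan-1-one (trans) | C=C(C)[C@H]1Oc2ccc(C(C)=O)cc2[C@@H]1O
F5 | step 12 | (Z)-2-{[tert-butyl(dimethyl)silyl]oxymethyl}but-2-enoic 2,4,6-trichlorobenzoic anhydride | C/C=C(\C(=O)OC(=O)c1c(Cl)cc(Cl)cc1Cl)CO[Si](C)(C)C(C)(C)C
F6 | step 4 | [5-(2-methyl-1,3-dioxolan-2-yl)-2-(prop-2-yn-1-yloxy)phenyl]methanol | C#CCOc1ccc(C2(C)OCCO2)cc1CO
F7 | step 4 | tert-butyl(dimethyl){[5-(2-methyl-1,3-dioxolan-2-yl)-2-(prop-2-yn-1-yloxy)phenyl]methoxy}silane | C#CCOc1ccc(C2(C)OCCO2)cc1CO[Si](C)(C)C(C)(C)C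
F8 | step 4 | tert-butyl(dimethyl){[5-(2-methyl-1,3-dioxolan-2-yl)-2-(propa-1,2-dien-1-yloxy)phenyl]methoxy}silane | C=C=COc1ccc(C2(C)OCCO2)cc1CO[Si](C)(C)C(C)(C)C
F9 | step 4 | [5-(2-methyl-1,3-dioxolan-2-yl)-2-(propa-1,2-dien-1-yloxy)phenyl]methanol | C=C=COc1ccc(C2(C)OCCO2)cc1CO
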